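**Remarks on the chemistry (assumptions)**

- Stannane 3 and sulfenyl imide 7 are taken as purchased reagents.
- The sense of induction of the selenophosphoramide on this alkene cannot be predicted with certainty. The route names the (S)-binaphthyl catalyst; its mirror image is used if a first run shows the antipode of 9.
- No structural error was found on checking. The anti adduct of the E alkene is (2S,3R)-9. C2 is S in 9 and 10 and R from 11 onward, although no bond at C2 changes: once sulfur has left C3, CH2O outranks C3.
- One design point is tightened: the primary alcohol has to be acetylated beside a free phenol, so an enzymatic acyl transfer is used (step 4).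

## Structural features

The target is an ester of (E)-ferulic acid, which carries a free para-phenol, with a primary neopentyl-type alcohol, the CH2OH group on C2 of a 2H-chromene. The chromene is a benzene ring fused to a 2H-pyran (O1, C2, C3=C4, C4a, C8a), with an acetyl group at C6 (para to O1) and a methoxy group at C8 (ortho to O1). C2 is the only stereocentre: a fully substituted ether carbon (O1, CH3, CH2O, C3) of R configuration with no neighbouring stereocentre, so a catalyst must set it. Fragile points are the 2H-chromene (acid, light or heat can open the pyran ring reversibly at O1–C2 and endanger C2), the cinnamate ester, the free phenol and the enolisable aryl methyl ketone. The real difficulty is to build the tetrasubstituted C2 enantioselectively, telling CH3 from CH2O, and to place C3=C4 without touching C2. The key step reads O1–C8a–C4a–C4–C3–C2(CH3)(CH2O) as a phenol oxygen with an ortho prenyl chain oxidised at its E-methyl group. A sulfenium ion attacks the C2=C3 alkene, O1 closes the pyran ring at the tertiary C2, and the sulfur left on C3 later leaves towards C4, the only neighbour with hydrogen.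

## Logic of the disconnections

17 to 16: the phenolic O–Si bond is cut. The cinnamate phenol must be masked while its acid is activated. The forward step must free the phenol without touching the ester or the chromene.

16 to 12 and 15: the ester C(=O)–O bond is cut, the only bond joining the two halves. This makes the route convergent. The forward step must acylate a hindered primary alcohol next to quaternary C2, so the alcohol oxygen has to be the nucleophile and no displacement at the neopentyl carbon is allowed.

15 to 13: both O–Si bonds are traced back to the free acid and phenol. The forward step must end with the silyl ester cleaved and the aryl silyl ether intact.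

12 to 11: the acetyl C–O bond on the primary oxygen is restored. That oxygen has to be masked through ring closure and sulfur removal. Its later removal must leave the ketone and the chromene alone.

11 to 9 (through 10): C3=C4 is replaced by a C3–S bond and a C4–H bond. This exposes the retron of the ring-closing step. Because C2 has no hydrogen the elimination has one direction only. It must run mildly enough not to open the pyran ring.

9 to 6 and 7: the O1–C2 and C3–S bonds are cut. This removes the pyran ring and both stereocentres and leaves an achiral phenol with an E-trisubstituted alkene. The forward step needs alkene face selection, oxygen attack at the tertiary carbon (6-endo) and a geometrically pure alkene.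

6 to 5: the acetate O–C(=O) bond is cut. The forward acetylation must choose the aliphatic hydroxyl over the phenol.

5 to 4: the C–O bond at the E-methyl group is cut, back to a plain prenyl chain. The forward oxidation must be E-selective and spare the phenol and the methyl ketone.

4 to 2 and 3: the aryl–CH2 bond is cut. The coupling must give the linear prenyl isomer.

2 to 1: the C–I bond is cut. Iodination must go ortho to the hydroxyl, the only free position it activates.

## Other disconnections considered

Alternative 1: The cut removes C4 from between C3 and C4a. Chroman-3-one A1 would come from the ring-contracted benzofuran-3-one A2, which already holds the quaternary stereocentre. In the forward key step BF3·OEt2 activates the C3 carbonyl of A2 and trimethylsilyldiazomethane adds. The aryl carbon then migrates as N2 leaves, forming C3–C4 and C4–C4a.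
- In its favour: the stereocentre is a spectator in the ring-forming step, so enantiocontrol and ring construction are decoupled. Aryl migration is the expected course, since the oxygen-bearing quaternary C2 migrates poorly. The C3 oxygen, like the sulfur of 9, can only be eliminated towards C4.
- Against it here: making A2 enantioselectively is a problem of the same rank as step 5 and only moves the difficulty. The carbonyl is a poorly electrophilic, ortho-oxygenated aryl ketone beside a quaternary centre. Epoxide formation and a second insertion compete, and chroman-3-ones enolise and air-oxidise easily. The ketone must still become the alkene (reduction, dehydration) and the bromide the acetyl group.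
- Comparison: it equals the chosen plan in the regiochemical logic of the double bond. It is better in that the key step creates no stereocentre. It is weaker in step economy by an estimated three to four steps and brings the acetyl group in late.

Alternative 2: The cut is the CH2–O bond, made by C–H oxidation of one of two enantiotopic methyl groups of the achiral acid A4. A4 would come from 1 by bromination, O-alkylation with an α-bromoisobutyrate and saponification. In the forward key step Pd(OAc)2 (divalent palladium), a chiral mono-protected amino acid-type ligand and tert-butyl hydroperoxide cleave one methyl C–H bond under carboxylate direction and close the β-lactone A3.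
- In its favour: the precursor is the simplest of all four plans. No alkene geometry is involved, and no tin, selenium or sulfur. The lactone differentiates the CH2O carbon from the future C3.
- Against it here: the key step closes no ring of the target and makes no skeletal C–C bond. C3 arrives at the acid oxidation level and C4 is missing. Lactone opening, reduction, one-carbon olefination and a 6-endo closure onto the aryl bromide (with 5-exo closure competing) would follow, with the ketone protected during hydride steps. The catalyst must tell apart two methyl groups on a carbon carrying a bulky di-ortho-substituted aryloxy group, and the strained α-aryloxy β-lactone is itself labile.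
- Comparison: it is better than the chosen plan in precursor simplicity and in atom economy of the stereo-defining step. It is equal in relying on a chiral catalyst. It is clearly weaker in step count and in ring construction.

Alternative 3: The cuts are C3=C4 (metathesis) and, one stage earlier, O1–C2 (allylic etherification). Diene A6, a tertiary allyl aryl ether with an ortho vinyl group, would give A5, which is identical with 12. In the forward key step (H2IMes)(PCy3)Cl2Ru=CHPh, the second-generation Grubbs catalyst, joins the C2 vinyl group and the styrenyl group and closes the 2H-pyran ring.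
- In its favour: A6 would come from 2 in two steps (vinylation, then palladium-catalysed asymmetric allylic etherification with a vinyl epoxide). The ring closure needs no protecting group, no sulfur and no heating above 40 °C. A5 would be reached in four steps from 1, against seven steps to 12 in the chosen route.
- Against it here: everything rests on the etherification. A di-ortho-substituted, acidic phenol must attack the more substituted terminus of a π-allyl palladium complex with high branched selectivity and high enantioselectivity. The tertiary allyl aryl ether A6 can ionise or undergo a [3,3] shift.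
- Comparison: in step economy and mildness this alternative is the better plan, and it is kept as the fallback for step 5. In catalyst control of C2 the two are equal. The chosen plan is stronger in one respect: its C–O bond forms intramolecularly and the tertiary carbon dictates the regiochemistry, not a ligand.

Key step: step 5

## Route

Step 1
Reactants: 1 acetovanillone [1-(4-hydroxy-3-methoxyphenyl)ethan-1-one]
Product: 2 5-iodoacetovanillone [1-(4-hydroxy-3-iodo-5-methoxyphenyl)ethan-1-one]
Conditions: NIS (1.05 equiv), TsOH·H2O (10 mol %), MeCN, 0 °C to rt
Reagents that add atoms: N-iodosuccinimide, O=C1CCC(=O)N1I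
Why: Electrophilic aromatic iodination; the hydroxyl directs to its only free ortho position (para is blocked by acetyl), and the acetyl group prevents a second iodination.

Step 2
Reactants: 2 5-iodoacetovanillone; 3 tributyl(3-methylbut-2-en-1-yl)stannane
Product: 4 5-prenylacetovanillone [1-[4-hydroxy-3-methoxy-5-(3-methylbut-2-en-1-yl)phenyl]ethan-1-one]
Conditions: Pd(PPh3)4 (5 mol %), DMF (degassed), 90 °C
Reagents that add atoms: none
Why: Stille coupling; zerovalent palladium inserts into the C–I bond, the allylstannane transmetallates and reductive elimination at the less hindered CH2 terminus should give the linear prenyl arene; the free phenol and the ketone are tolerated by the neutral conditions.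

Step 3
Reactants: 4 5-prenylacetovanillone
Product: 5 1-[4-hydroxy-3-[(2E)-4-hydroxy-3-methylbut-2-en-1-yl]-5-methoxyphenyl]ethan-1-one
Conditions: SeO2 (0.5 equiv), t-BuOOH (70 % aq, 2.5 equiv), salicylic acid (0.1 equiv), CH2Cl2, 0 °C to rt, stopped before full conversion
Reagents that add atoms: selenium dioxide, O=[Se]=O; tert-butyl hydroperoxide, CC(C)(C)OO
Why: Riley-type allylic oxidation; an ene reaction at the more substituted alkene carbon followed by a [2,3]-sigmatropic shift oxidises the methyl group trans to the chain and should give the E allylic alcohol; sub-stoichiometric selenium at room temperature limits over-oxidation to the enal and leaves the aryl methyl ketone, which needs hot stoichiometric SeO2, alone.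

Step 4
Reactants: 5 (E)-allylic alcohol
Product: 6 (2E)-4-(5-acetyl-2-hydroxy-3-methoxyphenyl)-2-methylbut-2-en-1-yl acetate
Conditions: vinyl acetate (5 equiv), immobilised Candida antarctica lipase B (Novozym 435), t-BuOMe, 30 °C
Reagents that add atoms: vinyl acetate, C=COC(C)=O
Why: Lipase-catalysed transesterification acylates primary aliphatic hydroxyl groups and leaves phenols untouched; release of acetaldehyde makes it irreversible, and the neutral conditions keep the E geometry.

Step 5
Reactants: 6 (E)-allylic acetate phenol; 7 N-(phenylthio)phthalimide [2-(phenylsulfanyl)isoindoline-1,3-dione]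
Product: 9 [(2S,3R)-6-acetyl-8-methoxy-2-methyl-3-(phenylsulfanyl)-3,4-dihydro-2H-chromen-2-yl]methyl acetate (S on C3 anti to O1 on C2), via thiiranium ion 8 (not isolated)
Conditions: 7 (1.1 equiv), (S)-4-(diisopropylamino)-3,5-dimethyl-4,5-dihydro-3H-dinaphtho[2,1-d:1',2'-f][1,3,2]diazaphosphepine 4-selenide (10 mol %), MsOH (0.5 equiv), CH2Cl2, −20 °C
Reagents that add atoms: none
Why: This is a Lewis base-catalysed enantioselective sulfenoetherification of an ortho-allyl phenol, a known reaction type. MsOH activates 7, the selenium of the chiral selenophosphoramide takes up PhS+ and hands it to one face of the electron-rich trisubstituted alkene of 6, giving thiiranium ion 8, which should hold its configuration at −20 °C. The phenol oxygen opens 8 at the tertiary carbon from the side opposite to sulfur, a 6-endo closure that forms O1–C2 with inversion and keeps the C3–S bond; loss of the proton gives 9 and phthalimide. C3 (R) is set by the catalyst-controlled face of sulfenium transfer, and C2 (S) follows from it because anti opening of the E alkene is stereospecific. The step needs face selectivity, 6-endo and not 5-exo opening, and attack on the alkene in preference to the ketone and the arene. The tertiary C2 carries most of the positive charge of 8 and draws the oxygen; the acetyl group deactivates the arene towards sulfenylation, and the low temperature keeps enolisation of the methyl ketone slow. The acetate survives the acid and keeps the primary oxygen from reacting with the sulfenium donor.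

Step 6
Reactants: 9 (2S,3R)-3-(phenylsulfanyl)chroman acetate
Product: 11 [(2R)-6-acetyl-8-methoxy-2-methyl-2H-chromen-2-yl]methyl acetate, via sulfoxide 10 (not isolated)
Conditions: H2O2 (30 % aq, 1.1 equiv), (CF3)2CHOH, rt; evaporate; toluene, pyridine (3 equiv), 95 °C, dark
Reagents that add atoms: none
Why: Hydrogen peroxide in hexafluoropropan-2-ol oxidises sulfides to sulfoxides and stops there; the peroxide oxygen sits in 10 and leaves again with the sulfur. Thermal syn elimination of the sulfoxide through a five-membered transition state can only take a hydrogen from benzylic C4 because C2 has none, giving the conjugated C3=C4 bond while C2 is untouched.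

Step 7
Reactants: 11 chromene acetate
Product: 12 1-[(2R)-2-(hydroxymethyl)-8-methoxy-2-methyl-2H-chromen-6-yl]ethan-1-one
Conditions: K2CO3 (0.2 equiv), MeOH, 0 °C to rt
Reagents that add atoms: none
Why: Base-catalysed transesterification with methanol removes the primary acetate; the chromene, the aryl ketone and the ether stereocentre are inert to catalytic methoxide.

Step 8
Reactants: 13 ferulic acid [(2E)-3-(4-hydroxy-3-methoxyphenyl)prop-2-enoic acid]
Product: 15 (2E)-3-[4-(tert-butyldimethylsilyloxy)-3-methoxyphenyl]prop-2-enoic acid, via bis-silyl derivative 14 (not isolated)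
Conditions: TBSCl (2.3 equiv), imidazole (5 equiv), DMF, rt; then AcOH/THF/H2O (3:1:1), rt
Reagents that add atoms: tert-butyldimethylsilyl chloride, CC(C)(C)[Si](C)(C)Cl
Why: Silylation covers both acidic OH groups; the silyl ester hydrolyses in aqueous acetic acid, whereas the aryl silyl ether survives, leaving the acid free for coupling and the phenol masked.

Step 9
Reactants: 12 chromene alcohol; 15 O-silyl ferulic acid
Product: 16 [(2R)-6-acetyl-8-methoxy-2-methyl-2H-chromen-2-yl]methyl (2E)-3-[4-(tert-butyldimethylsilyloxy)-3-methoxyphenyl]prop-2-enoate
Conditions: DCC (1.5 equiv), DMAP (0.3 equiv), CH2Cl2, 0 °C to rt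
Reagents that add atoms: none
Why: Steglich esterification; the carbodiimide activates the acid and 4-dimethylaminopyridine passes the acyl group to the hindered primary alcohol, whose oxygen is the nucleophile, so no substitution occurs at the neopentyl carbon and C2 and the E alkene are untouched.

Step 10
Reactants: 16 silyl-protected ester
Product: 17 target, [(2R)-6-acetyl-8-methoxy-2-methyl-2H-chromen-2-yl]methyl (2E)-3-(4-hydroxy-3-methoxyphenyl)prop-2-enoate
Conditions: Bu4NF (1.1 equiv), AcOH (1.2 equiv), THF, 0 °C
Reagents that add atoms: none
Why: Fluoride cleaves the aryl O–Si bond; the acetic acid buffer protonates the phenoxide at once, so the cinnamate ester and the chromene should not be attacked.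

## Compound list

1 | acetovanillone, 1-(4-hydroxy-3-methoxyphenyl)ethan-1-one | CC(=O)c1ccc(O)c(OC)c1 | starting material
2 | 1-(4-hydroxy-3-iodo-5-methoxyphenyl)ethan-1-one | CC(=O)c1cc(OC)c(O)c(I)c1 | intermediate
3 | tributyl(3-methylbut-2-en-1-yl)stannane | CCCC[Sn](CCCC)(CCCC)CC=C(C)C | starting material
4 | 1-[4-hydroxy-3-methoxy-5-(3-methylbut-2-en-1-yl)phenyl]ethan-1-one | CC(=O)c1cc(OC)c(O)c(CC=C(C)C)c1 | intermediate
5 | 1-[4-hydroxy-3-[(2E)-4-hydroxy-3-methylbut-2-en-1-yl]-5-methoxyphenyl]ethan-1-one | CC(=O)c1cc(OC)c(O)c(C/C=C(\C)CO)c1 | intermediate
6 | (2E)-4-(5-acetyl-2-hydroxy-3-methoxyphenyl)-2-methylbut-2-en-1-yl acetate | CC(=O)c1cc(OC)c(O)c(C/C=C(\C)COC(C)=O)c1 | intermediate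
7 | N-(phenylthio)phthalimide, 2-(phenylsulfanyl)isoindoline-1,3-dione | O=C1c2ccccc2C(=O)N1Sc1ccccc1 | starting material
8 | (2R,3R)-2-(acetoxymethyl)-3-(5-acetyl-2-hydroxy-3-methoxybenzyl)-2-methyl-1-phenylthiiran-1-ium, configuration at sulfur open, not isolated | CC(=O)OC[C@@]1(C)[S+](c2ccccc2)[C@@H]1Cc1cc(C(C)=O)cc(OC)c1O | intermediate
9 | [(2S,3R)-6-acetyl-8-methoxy-2-methyl-3-(phenylsulfanyl)-3,4-dihydro-2H-chromen-2-yl]methyl acetate | CC(=O)OC[C@@]1(C)[C@H](Sc2ccccc2)Cc2cc(C(C)=O)cc(OC)c2O1 | intermediate
10 | [(2S,3R)-6-acetyl-8-methoxy-2-methyl-3-(phenylsulfinyl)-3,4-dihydro-2H-chromen-2-yl]methyl acetate, both epimers at sulfur, not isolated | CC(=O)OC[C@@]1(C)[C@H](S(=O)c2ccccc2)Cc2cc(C(C)=O)cc(OC)c2O1 | intermediate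
11 | [(2R)-6-acetyl-8-methoxy-2-methyl-2H-chromen-2-yl]methyl acetate | CC(=O)OC[C@@]1(C)C=Cc2cc(C(C)=O)cc(OC)c2O1 | intermediate
12 | 1-[(2R)-2-(hydroxymethyl)-8-methoxy-2-methyl-2H-chromen-6-yl]ethan-1-one | OC[C@@]1(C)C=Cc2cc(C(C)=O)cc(OC)c2O1 | intermediate
13 | ferulic acid, (2E)-3-(4-hydroxy-3-methoxyphenyl)prop-2-enoic acid | COc1cc(/C=C/C(=O)O)ccc1O | starting material
14 | tert-butyldimethylsilyl (2E)-3-[4-(tert-butyldimethylsilyloxy)-3-methoxyphenyl]prop-2-enoate, not isolated | COc1cc(/C=C/C(=O)O[Si](C)(C)C(C)(C)C)ccc1O[Si](C)(C)C(C)(C)C | intermediate
15 | (2E)-3-[4-(tert-butyldimethylsilyloxy)-3-methoxyphenyl]prop-2-enoic acid | COc1cc(/C=C/C(=O)O)ccc1O[Si](C)(C)C(C)(C)C | intermediate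
16 | [(2R)-6-acetyl-8-methoxy-2-methyl-2H-chromen-2-yl]methyl (2E)-3-[4-(tert-butyldimethylsilyloxy)-3-methoxyphenyl]prop-2-enoate | COc1cc(/C=C/C(=O)OC[C@@]2(C)C=Cc3cc(C(C)=O)cc(OC)c3O2)ccc1O[Si](C)(C)C(C)(C)C | intermediate
17 | [(2R)-6-acetyl-8-methoxy-2-methyl-2H-chromen-2-yl]methyl (2E)-3-(4-hydroxy-3-methoxyphenyl)prop-2-enoate | COc1cc(/C=C/C(=O)OC[C@@]2(C)C=Cc3cc(C(C)=O)cc(OC)c3O2)ccc1O | target

## Step count and risks

Total step count: 10. Longest linear sequence: 9 (steps 1 to 7, 9 and 10, from 1 to 17); step 8 is the only side branch.

Least certain steps:

Step 5 (key step). The acetyl group makes the phenol a weak nucleophile, so ring closure may be slow. Sulfenium exchange between alkenes and the uncatalysed background reaction would then lower the enantiomeric purity. The acetate carbonyl oxygen may also open the thiiranium ion at C2 in competition with the phenol. Acid-promoted sulfenylation next to the ketone is a further drain. Any Z isomer in 6 would be carried into the wrong configuration at C2. The fallback changes the approach and sets out from 2: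
- Suzuki–Miyaura vinylation with potassium vinyltrifluoroborate (PdCl2(dppf), Cs2CO3, THF/H2O, 80 °C) would give 1-(4-hydroxy-3-methoxy-5-vinylphenyl)ethan-1-one F1.
- Asymmetric allylic etherification of F1 with 2-methyl-2-vinyloxirane (Pd2(dba)3·CHCl3, the matching enantiomer of N,N'-cyclohexane-1,2-diylbis[2-(diphenylphosphanyl)benzamide], CH2Cl2, rt) would give the tertiary ether 1-[4-{[(2R)-1-hydroxy-2-methylbut-3-en-2-yl]oxy}-3-methoxy-5-vinylphenyl]ethan-1-one F2, the same compound as A6.
- Ring-closing metathesis of F2 with (H2IMes)(PCy3)Cl2Ru=CHPh (CH2Cl2, 40 °C) comes back to the route at 12.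

Step 3. The allylic alcohol may be oxidised further to the enal, the free ortho-prenyl phenol may undergo oxidative side reactions, and conversion must be held back to limit both. The fallback sets out from 4:
- Cross-metathesis of the prenyl group with methacrolein ((H2IMes)Cl2Ru=CH(C6H4-2-OiPr), the second-generation Hoveyda–Grubbs catalyst, CH2Cl2, 40 °C) would give (2E)-4-(5-acetyl-2-hydroxy-3-methoxyphenyl)-2-methylbut-2-enal F3, with thermodynamic E control.
- Aldehyde-selective reduction of F3 (NaBH4, EtOH/CH2Cl2, −78 °C), which the deactivated para-hydroxy aryl ketone should survive, comes back at 5.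

Step 6. At the thermolysis temperature the chromene may open and re-close reversibly at O1–C2 by electrocyclisation, which would erode the enantiomeric purity. The sulfenic acid may add back to the new styrenyl bond. Over-oxidation to the sulfone would block elimination. The fallback sets out from 9:
- S-methylation with MeOTf (CH2Cl2, 0 °C) would give [(2S,3R)-2-(acetoxymethyl)-6-acetyl-8-methoxy-2-methyl-3,4-dihydro-2H-chromen-3-yl](methyl)(phenyl)sulfonium triflate F4.
- Anti elimination of F4 with DBU at rt removes a benzylic C4 hydrogen and methyl phenyl sulfide and comes back at 11 without heating.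

Step 2. The allyl group may couple through its substituted terminus (allylic transposition), and the phenol may protodestannylate 3. The fallback sets out from 1:
- O-allylation (allyl bromide, K2CO3, acetone) would give 1-[3-methoxy-4-(prop-2-en-1-yloxy)phenyl]ethan-1-one F5.
- Aromatic Claisen rearrangement of F5 (N,N-diethylaniline, 190 °C) would give 1-[4-hydroxy-3-methoxy-5-(prop-2-en-1-yl)phenyl]ethan-1-one F6.
- Cross-metathesis of F6 with 2-methylbut-2-ene ((H2IMes)(PCy3)Cl2Ru=CHPh, CH2Cl2, 40 °C) comes back at 4.

Step 9. Acylation of the neopentyl-type alcohol may be slow, which lets the activated acid rearrange to an unreactive N-acylurea. The fallback sets out from 12: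
- Heating with Meldrum's acid (toluene, 100 °C) would give the malonate half ester 3-{[(2R)-6-acetyl-8-methoxy-2-methyl-2H-chromen-2-yl]methoxy}-3-oxopropanoic acid F7.
- Knoevenagel–Doebner condensation of F7 with vanillin (pyridine, piperidine cat., 50 °C), with decarboxylation, builds the E cinnamate without phenol protection and comes back at 17.

## Further compounds

F1 | step 5 | 1-(4-hydroxy-3-methoxy-5-vinylphenyl)ethan-1-one | CC(=O)c1cc(OC)c(O)c(C=C)c1
F2 | step 5 | 1-[4-{[(2R)-1-hydroxy-2-methylbut-3-en-2-yl]oxy}-3-methoxy-5-vinylphenyl]ethan-1-one | OC[C@@](C)(C=C)Oc1c(C=C)cc(C(C)=O)cc1OC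
F3 | step 3 | (2E)-4-(5-acetyl-2-hydroxy-3-methoxyphenyl)-2-methylbut-2-enal | CC(=O)c1cc(OC)c(O)c(C/C=C(\C)C=O)c1
F4 | step 6 | [(2S,3R)-2-(acetoxymethyl)-6-acetyl-8-methoxy-2-methyl-3,4-dihydro-2H-chromen-3-yl](methyl)(phenyl)sulfonium trifluoromethanesulfonate | CC(=O)OC[C@@]1(C)[C@H]([S+](C)c2ccccc2)Cc2cc(C(C)=O)cc(OC)c2O1.[O-]S(=O)(=O)C(F)(F)F
F5 | step 2 | 1-[3-methoxy-4-(prop-2-en-1-yloxy)phenyl]ethan-1-one | CC(=O)c1ccc(OCC=C)c(OC)c1
F6 | step 2 | 1-[4-hydroxy-3-methoxy-5-(prop-2-en-1-yl)phenyl]ethan-1-one | CC(=O)c1cc(OC)c(O)c(CC=C)c1
F7 | step 9 | 3-{[(2R)-6-acetyl-8-methoxy-2-methyl-2H-chromen-2-yl]methoxy}-3-oxopropanoic acid | OC(=O)CC(=O)OC[C@@]1(C)C=Cc2cc(C(C)=O)cc(OC)c2O1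
A1 | alternative 1 | (2S)-6-bromo-2-[(tert-butyldimethylsilyloxy)methyl]-8-methoxy-2-methyl-2H-chromen-3(4H)-one | CC(C)(C)[Si](C)(C)OC[C@@]1(C)C(=O)Cc2cc(Br)cc(OC)c2O1
A2 | alternative 1 | (2S)-5-bromo-2-[(tert-butyldimethylsilyloxy)methyl]-7-methoxy-2-methyl-1-benzofuran-3(2H)-one | CC(C)(C)[Si](C)(C)OC[C@@]1(C)C(=O)c2cc(Br)cc(OC)c2O1
A3 | alternative 2 | (3S)-3-(4-acetyl-2-bromo-6-methoxyphenoxy)-3-methyloxetan-2-one | O=C1OC[C@]1(C)Oc1c(Br)cc(C(C)=O)cc1OC
A4 | alternative 2 | 2-(4-acetyl-2-bromo-6-methoxyphenoxy)-2-methylpropanoic acid | CC(=O)c1cc(Br)c(OC(C)(C)C(=O)O)c(OC)c1
A5 | alternative 3 | 1-[(2R)-2-(hydroxymethyl)-8-methoxy-2-methyl-2H-chromen-6-yl]ethan-1-one | OC[C@@]1(C)C=Cc2cc(C(C)=O)cc(OC)c2O1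
A6 | alternative 3 | 1-[4-{[(2R)-1-hydroxy-2-methylbut-3-en-2-yl]oxy}-3-methoxy-5-vinylphenyl]ethan-1-one | OC[C@@](C)(C=C)Oc1c(C=C)cc(C(C)=O)cc1OC
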